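**Assumption:** the target SMILES has no stereocentre and the macrocycle is taken as conformationally mobile (achiral), so there is no configuration to set or protect.

## Retrosynthetic overview

1. The 15-membered ring is closed last by a radical C–C bond formation at C3–C4 of the heptanoid chain (C1 on the hydroxylated ring B, C=O at C5). An α-keto radical at C4 adds to the terminal alkene of an ortho-allyl group on ring B.
2. The allyl group and the free C3-OH of ring B come together from an aromatic Claisen rearrangement; the radical precursor (ICH2–C=O) comes from the methyl ketone by kinetic enol silylation/iodination.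
3. The diaryl ether is made earlier, intermolecularly, by Ullmann coupling of 2-methoxyresorcinol with a 3-bromo-4-methoxyphenyl butanone.
4. 2-Methoxyresorcinol comes from phenol (ortho-dibromination, O-methylation, double hydroxylation); the bromo ketone comes from 2-bromophenol and methyl vinyl ketone.
5. Ring order: both benzene rings are bought; the only ring formed is the macrocycle, in the final step.

## Route

**Step 1**
Reactants: 1 phenol
Product: 2 2,6-dibromophenol
Conditions: Br2 (2.0 equiv), t-BuNH2 (4 equiv), toluene, −70 °C → rt
Reagents that add atoms: bromine, BrBr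
Why: amine-mediated ortho-selective electrophilic bromination (the N-bromoamine delivers Br to both ortho positions through the phenol H-bond, leaving the para position free).

**Step 2**
Reactants: 2 2,6-dibromophenol
Product: 3 1,3-dibromo-2-methoxybenzene
Conditions: MeI, K2CO3, acetone, reflux
Reagents that add atoms: iodomethane, CI
Why: Williamson O-methylation of the hindered but acidic phenol fixes the central OMe of ring B.

**Step 3**
Reactants: 3 1,3-dibromo-2-methoxybenzene
Product: 4 2-methoxybenzene-1,3-diol (2-methoxyresorcinol)
Conditions: Pd2(dba)3 (2 mol %), tBuXPhos (8 mol %), KOH (6 equiv), dioxane/H2O 1:1, 100 °C, degassed; then 1 M HCl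
Reagents that add atoms: potassium hydroxide, [K+].[OH-]
Why: Buchwald-type Pd-catalysed hydroxylation of both mono-ortho-substituted C–Br bonds gives the symmetric diol with the OMe locked between the two oxygens.

**Step 4**
Reactants: 5 2-bromophenol; 6 but-3-en-2-one (methyl vinyl ketone, 1.3 equiv, slow addition)
Product: 7 4-(3-bromo-4-hydroxyphenyl)butan-2-one
Conditions: TfOH (10 mol %), 1,2-dichloroethane, 0 °C → rt
Reagents that add atoms: none
Why: acid-catalysed Friedel–Crafts conjugate addition (hydroarylation of the enone, as in the raspberry-ketone process) occurs para to the OH, giving the four-carbon ketone chain C7–C4.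

**Step 5**
Reactants: 7 4-(3-bromo-4-hydroxyphenyl)butan-2-one
Product: 8 4-(3-bromo-4-methoxyphenyl)butan-2-one
Conditions: MeI, K2CO3, acetone, reflux
Reagents that add atoms: iodomethane, CI
Why: Williamson O-methylation; carbonate does not enolise the ketone enough to C-alkylate it.

**Step 6**
Reactants: 8 4-(3-bromo-4-methoxyphenyl)butan-2-one; 4 2-methoxybenzene-1,3-diol (2.5–3 equiv, excess recovered)
Product: 9 4-[3-(3-hydroxy-2-methoxyphenoxy)-4-methoxyphenyl]butan-2-one
Conditions: CuI (10 mol %), N,N-dimethylglycine·HCl (30 mol %), Cs2CO3, dioxane, 100 °C, Ar
Reagents that add atoms: none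
Why: ligand-accelerated Ullmann diaryl ether coupling; the excess of the symmetric diol makes mono-arylation dominant and leaves one OH for the next step.

**Step 7**
Reactants: 9; 10 allyl bromide (1.3 equiv)
Product: 11 4-{4-methoxy-3-[2-methoxy-3-(prop-2-en-1-yloxy)phenoxy]phenyl}butan-2-one
Conditions: K2CO3, acetone, reflux
Reagents that add atoms: none
Why: Williamson O-allylation of the only phenol; the methyl ketone is untouched under carbonate.

**Step 8**
Reactants: 11
Product: 12 4-{3-[3-hydroxy-2-methoxy-4-(prop-2-en-1-yl)phenoxy]-4-methoxyphenyl}butan-2-one
Conditions: PhNEt2, 195 °C, sealed tube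
Reagents that add atoms: none
Why: aromatic Claisen rearrangement; one ortho position carries OMe, so the [3,3] shift delivers the allyl group (C1–C3) to the only free ortho carbon, para to the diaryl ether oxygen, and regenerates the C3-OH.

**Step 9**
Reactants: 12
Product: 13 1-iodo-4-{4-methoxy-3-[2-methoxy-4-(prop-2-en-1-yl)-3-(triethylsilyloxy)phenoxy]phenyl}butan-2-one
Conditions: LDA (2.3 equiv), TESCl (2.5 equiv), THF, −78 → 0 °C; then NIS (1.05 equiv), −78 → 0 °C, dark
Reagents that add atoms: chlorotriethylsilane, CC[Si](Cl)(CC)CC; N-iodosuccinimide, O=C1CCC(=O)N1I
Why: kinetic deprotonation at the methyl group with in-situ silyl trapping gives the terminal silyl enol ether (and the aryl TES ether), and electrophilic iodination of the enol ether places iodine on C4 only.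

**Step 10**
Reactants: 13
Product: 14 juglanin A
Conditions: (Bu3Sn)2 (0.2 equiv), hν (sunlamp), benzene, 80 °C, 2 mM; then Bu3SnH (1.5 equiv), AIBN, 80 °C; then TBAF, THF, rt
Reagents that add atoms: none
Why: Proposed new method: C–I homolysis gives the electrophilic α-keto radical at C4, which adds 15-endo to the terminal CH2 of the allyl group (polarity-matched, chain pre-folded by the diaryl ether hinge); the C2 radical takes iodine from another molecule of 13 to carry the chain, Bu3SnH then removes the iodine and fluoride cleaves the TES ether (which prevents phenolic O–H from quenching the chain). Closest known chemistry is Curran/Kharasch-type iodine-atom-transfer radical cyclisation, including endo macrocyclisation of ω-alkenyl α-iodo esters, and Porter-type endo radical macrocyclisation to macrocyclic ketones. No stereocentre is formed.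

## Compound list

1 | phenol | Oc1ccccc1 | starting material
2 | 2,6-dibromophenol | Oc1c(Br)cccc1Br | intermediate
3 | 1,3-dibromo-2-methoxybenzene | COc1c(Br)cccc1Br | intermediate
4 | 2-methoxybenzene-1,3-diol | COc1c(O)cccc1O | intermediate
5 | 2-bromophenol | Oc1ccccc1Br | starting material
6 | but-3-en-2-one (methyl vinyl ketone) | CC(=O)C=C | starting material
7 | 4-(3-bromo-4-hydroxyphenyl)butan-2-one | CC(=O)CCc1ccc(O)c(Br)c1 | intermediate
8 | 4-(3-bromo-4-methoxyphenyl)butan-2-one | CC(=O)CCc1ccc(OC)c(Br)c1 | intermediate
9 | 4-[3-(3-hydroxy-2-methoxyphenoxy)-4-methoxyphenyl]butan-2-one | CC(=O)CCc1ccc(OC)c(Oc2cccc(O)c2OC)c1 | intermediate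
10 | allyl bromide (3-bromoprop-1-ene) | C=CCBr | starting material
11 | 4-{4-methoxy-3-[2-methoxy-3-(prop-2-en-1-yloxy)phenoxy]phenyl}butan-2-one | CC(=O)CCc1ccc(OC)c(Oc2cccc(OCC=C)c2OC)c1 | intermediate
12 | 4-{3-[3-hydroxy-2-methoxy-4-(prop-2-en-1-yl)phenoxy]-4-methoxyphenyl}butan-2-one | CC(=O)CCc1ccc(OC)c(Oc2ccc(CC=C)c(O)c2OC)c1 | intermediate
13 | 1-iodo-4-{4-methoxy-3-[2-methoxy-4-(prop-2-en-1-yl)-3-(triethylsilyloxy)phenoxy]phenyl}butan-2-one | ICC(=O)CCc1ccc(OC)c(Oc2ccc(CC=C)c(O[Si](CC)(CC)CC)c2OC)c1 | intermediate
14 | juglanin A (15-membered meta,para-bridged diaryl ether heptanoid ketone, no stereocentre) | COc1ccc2cc1Oc1ccc(c(O)c1OC)CCCCC(=O)CC2 | target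

## Step count and risks

Total steps: 10 (three on the ring-B branch, two on the ring-A branch, five after convergence).
Longest linear sequence: 8 (steps 1, 2, 3, 6, 7, 8, 9, 10).

Steps most likely to fail:

1. **Step 10 (radical macrocyclisation).** Oligomerisation, reversible attack of the α-keto radical on ring A, or premature reduction may win over the 15-endo closure. Fallback: invert the polarity and move the ring-closing bond to C2–C3. A 2-arylethyl radical on ring B (CH2CH2I installed by MOM-directed ortho-lithiation/ethylene oxide) adds 15-endo to a ring-A vinyl ketone (from an aryl iodide and penta-1,4-dien-3-ol by Heck/isomerisation) under Bu3SnH high-dilution conditions (Porter-type macrocyclisation).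

2. **Step 9 (regioselective α-iodination).** Enolisation toward C6, incomplete silylation of the hindered phenoxide, or iodination of the electron-rich ring would spoil the precursor. Fallback: avoid enolisation altogether by carrying the ring-A chain as a 3-arylpropanoic ester (acrylate in place of methyl vinyl ketone), and after the Claisen step convert acid → acid chloride → diazoketone → iodomethyl ketone with HI, which fixes the iodine position by construction.

3. **Step 4 (hydroarylation of 2-bromophenol with methyl vinyl ketone).** Enone polymerisation, ortho attack/chroman formation or bisphenol-type condensation may lower the yield. Fallback: para-iodinate 2-bromophenol (NIS), O-methylate, and attach the chain by a chemoselective Jeffery–Heck/redox-isomerisation of the C–I bond with but-3-en-2-ol, which gives 8 directly.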